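All runs were generated by integration for substances that don't exist; the scatter is artificial.

3 questions stand on this one flask, and a single time, the life of the solid reagent, carries the first.

| flask | solid substrate | solid reagent | remark | time |
|---|---|---|---|---|
| ash | 0.21 M | 0.16 M | run made earlier |  |
| cedar | 0.21 M | 0.63 M | run made earlier |  |
| flask | 0.21 M | 0.315 M |  | 8.0 min |

| run | time / min | target / % | solid substrate / % |
|---|---|---|---|
| ash | 0.417 | 0.8 | 87.6 |
| ash | 0.667 | 1.2 | 83.3 |
| ash | 1.00 | 2.6 | 78.4 |
| ash | 2.00 | 10.9 | 69.3 |
| ash | 3.00 | 19.7 | 59.5 |
| ash | 5.00 | 30.3 | 46.3 |
| cedar | 0.333 | 0.3 | 89.3 |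
| cedar | 1.00 | 3.7 | 78.1 |
| cedar | 1.50 | 6.2 | 72.9 |
| cedar | 2.50 | 14.8 | 64.7 |
| cedar | 4.00 | 28.4 | 51.3 |
| cedar | 5.00 | 37.0 | 42.7 |

(each reading ± 0.5 percentage points)

- solid substrate, solid reagent is a solid; its amount is given per volume of the solution
- at the start none of the solid substrate is in solution
- at the start none of the solid reagent is in solution

1. amount of target at 8.0 min, in percent of the solid substrate charged
2. the change that raises the amount of target at 8.0 min, in percent of the solid substrate charged most ("none" if none brings more than 2 percentage points) (theta / gamma / alpha / zeta / none)
3. amount of target at 8.0 min, in percent of the solid substrate charged, after theta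

- theta: doubling the solubility of the solid substrate, all else as stated
- gamma: doubling the dissolution coefficient of the solid reagent, all else as stated
- alpha: doubling the dissolution coefficient of the solid substrate, all else as stated
- zeta: doubling the solubility of the solid reagent, all else as stated

Once started, target climbs along a line of slope s in each run, and L is the lag before that line starts.

s = 0.0888 /min (cedar), 0.0880 /min (ash)

These readings give nearly one slope, though the cedar run holds 3.94 times the reagent of the ash run. So we take the feed of reagent into solution as independent of its charge.

L = 0.833 min

The ash run leaves this line between 3.00 min and 4.25 min, where the line reaches its last reading. We take the midpoint and scale it by charge to get τ, the lifetime of the solid reagent at steady feed: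

τ = 7.13 min

We reckon two extremes for the flask. In the first, the solid reagent outlasts the run and target stays on the line; in the second, target stops dead at τ.

s(t − L) = 63.6%

s(τ − L) = 55.9%

Since τ falls just short of 8.0 min, and what has dissolved by then can still react, we commit to the middle, 59.8%.

The forecast gave 61% (56% to 65%), chose theta, and put 71% (64% to 75%) after it: “Theta looks best, but the margin is uncertain”.

The flask gives 61.2%. The best change is theta, worth 22 percentage points and reaching 83.6%; alpha brings 5.8 points, gamma 0.41 points, zeta −2 points.

    2 partner → homo dimer (k = 0.00330 /M/s)
    dissolved substrate + partner → target (k = 0.130 /M/s)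
    solid substrate ⇌ dissolved substrate, rate k3*(cs3 - [dissolved substrate]) while solid is left; crystals form when [dissolved substrate] > cs3 (solubility = 0.0560 M, k = 0.0250 /s)
    solid reagent ⇌ partner, rate k4*(cs4 - [partner]) while solid is left; crystals form when [partner] > cs4 (solubility = 0.120 M, k = 0.0110 /s)
    partner → decomposed reagent (k = 0.00670 /s)

Solid reagent falls from 65.7% at 2.00 min to 38.4% at 4.00 min, a pace that, carried straight on, reaches zero at 6.81 min against our τ of 7.13 min, and this limiting reagent stands at 0% at 8.00 min. Up to that time 1.50 equiv of it, counted against the solid substrate charged, dissolved net, and the step to decomposed reagent had a net turnover of 74.1% of the substrate charge, above the 61.2% of the step to target.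

The same flask read at 2.0 min stands before τ, so the line gives 10.4% of target. Computed, it holds 10.9% of target.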